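**Retrosynthetic overview**
1. Vicolide D ⇐ its 6‑O‑MOM ether (last step: acetal cleavage). The (2R,3R)‑epoxyangelate is carried from an early ester; the acid comes from Sharpless epoxidation of angelyl alcohol.
2. Key operation: an acyclic bis(vinyl halide) is hydroborated and doubly carbonylated in one flask. The γ‑lactone closes first (C11–I + CO + 8‑OH), then the ten‑membered carbocycle (C1–Br + CO + C3–B), so C12 and C2 both come from CO.
3. Seco compound ⇐ Nozaki–Hiyama addition (C7–C8) of a (Z)‑2‑iodoallyl bromide to (Z)‑4‑bromo‑3‑methylbut‑3‑enal (from 3‑butyn‑1‑ol).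
4. Allyl bromide ⇐ cross‑metathesis, α‑iodination and reduction of the ester of the Brown alkoxyallylboration product of methacrolein (sets C5, C6; C4 is set later by hydroboration).
5. Ring order: γ‑lactone, then ten‑membered ring, in the same operation; before it only the side‑chain epoxide exists.

Assumption: allyl methoxymethyl ether, methyl angelate and 3‑butyn‑1‑ol are taken as commercial; "C1–C13" refers to germacrane numbering of vicolide D (C1–C10 ring, C11–C13 lactone).

**Step 1**
Reactants: 1 3-butyn-1-ol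
Product: 3 (Z)-4-bromo-3-methylbut-3-en-1-ol, via cyclic alkenylalane 2 (not isolated)
Conditions: Me3Al (3 equiv), Cp2ZrCl2 (0.25 equiv), (CH2Cl)2, 23 °C then reflux 72 h; NBS, THF, −30 °C
Reagents that add atoms: trimethylaluminium C[Al](C)C; N-bromosuccinimide O=C1CCC(=O)N1Br
Why: Cp2ZrCl2-catalysed Negishi carboalumination gives the syn adduct, which on heating isomerises to the chelated cyclic alane with Al cis to the oxyethyl chain, and brominolysis with retention gives the (Z)-vinyl bromide.

**Step 2**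
Reactants: 3 (Z)-4-bromo-3-methylbut-3-en-1-ol
Product: 4 (Z)-4-bromo-3-methylbut-3-enal
Conditions: Dess–Martin periodinane, CH2Cl2, 0 °C; used crude
Reagents that add atoms: none
Why: Dess–Martin oxidation under near-neutral conditions gives the β,γ-unsaturated aldehyde without conjugation or loss of the Z geometry.

**Step 3**
Reactants: 5 methyl angelate
Product: 6 (Z)-2-methylbut-2-en-1-ol
Conditions: iBu2AlH (2.2 equiv), CH2Cl2, −78 °C
Reagents that add atoms: none
Why: 1,2-reduction of the enoate by the aluminium hydride keeps the Z double bond.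

**Step 4**
Reactants: 6 (Z)-2-methylbut-2-en-1-ol
Product: 7 [(2S,3R)-2,3-dimethyloxiran-2-yl]methanol
Conditions: Ti(OiPr)4 (10 mol %), L-(+)-diethyl tartrate (12 mol %), tBuOOH, 4 Å MS, CH2Cl2, −20 °C
Reagents that add atoms: tert-butyl hydroperoxide CC(C)(C)OO
Why: Sharpless asymmetric epoxidation with Ti(OiPr)4 and natural L-(+)-tartrate delivers oxygen to the face that gives the (2S,3R)-epoxy alcohol (the same sense as nerol giving its 2S,3R epoxide), and any minor enantiomer is removed later as a diastereomeric ester.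

**Step 5**
Reactants: 7 [(2S,3R)-2,3-dimethyloxiran-2-yl]methanol
Product: 8 (2R,3R)-2,3-dimethyloxirane-2-carboxylic acid
Conditions: RuCl3 (2 mol %), NaIO4 (3 equiv), CCl4/MeCN/H2O, rt
Reagents that add atoms: sodium periodate [Na+].[O-]I(=O)(=O)=O
Why: Catalytic RuO4 oxidation (Sharpless RuCl3/NaIO4) takes the primary alcohol to the acid without opening the epoxide, and the descriptor at C2 changes from S to R only through CIP priorities.

**Step 6**
Reactants: 9 allyl methoxymethyl ether; 10 methacrolein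
Product: 12 (3R,4R)-4-(methoxymethoxy)-2-methylhexa-1,5-dien-3-ol, via allylborane 11 (not isolated)
Conditions: 9, s-BuLi, THF, −78 °C; (−)-Ipc2BOMe; BF3·OEt2; then 10, −78 °C; NaOH, H2O2
Reagents that add atoms: none
Why: Brown alkoxyallylboration through a chair transition state gives the syn product from the (Z)-γ-alkoxyallylborane, the isopinocampheyl groups from (+)-α-pinene set the absolute configuration (C5 and C6 of vicolide D), and the C5 hydroxyl is left free while the C6 oxygen is protected.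

**Step 7**
Reactants: 8 (2R,3R)-2,3-dimethyloxirane-2-carboxylic acid; 12 (3R,4R)-4-(methoxymethoxy)-2-methylhexa-1,5-dien-3-ol
Product: 14 (3R,4R)-4-(methoxymethoxy)-2-methylhexa-1,5-dien-3-yl (2R,3R)-2,3-dimethyloxirane-2-carboxylate, via mixed anhydride 13 (not isolated)
Conditions: 8, 2,4,6-Cl3C6H2COCl, Et3N, THF, rt; then 12, DMAP, toluene, rt
Reagents that add atoms: none
Why: Yamaguchi esterification through the mixed anhydride acylates the hindered allylic alcohol with the hindered epoxy acid without touching a stereocenter.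

**Step 8**
Reactants: 14 (3R,4R)-4-(methoxymethoxy)-2-methylhexa-1,5-dien-3-yl (2R,3R)-2,3-dimethyloxirane-2-carboxylate; 15 crotonaldehyde
Product: 16 (2E,4R,5R)-4-(methoxymethoxy)-6-methyl-1-oxohepta-2,6-dien-5-yl (2R,3R)-2,3-dimethyloxirane-2-carboxylate
Conditions: 15 (5 equiv), RuCl2(H2IMes)(=CH-C6H4-2-OiPr) (second-generation Hoveyda–Grubbs catalyst, 5 mol %), CH2Cl2, 40 °C
Reagents that add atoms: none
Why: Olefin cross-metathesis engages only the monosubstituted vinyl group (the 1,1-disubstituted isopropenyl group is too hindered) and gives the (E)-enal.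

**Step 9**
Reactants: 16 (2E,4R,5R)-4-(methoxymethoxy)-6-methyl-1-oxohepta-2,6-dien-5-yl (2R,3R)-2,3-dimethyloxirane-2-carboxylate
Product: 17 (2Z,4R,5R)-2-iodo-4-(methoxymethoxy)-6-methyl-1-oxohepta-2,6-dien-5-yl (2R,3R)-2,3-dimethyloxirane-2-carboxylate
Conditions: I2, K2CO3, DMAP (20 mol %), THF/H2O, rt
Reagents that add atoms: iodine II
Why: Amine-catalysed α-iodination of the enal (Baylis–Hillman-type addition, iodination, elimination) gives the (Z)-2-iodoenal.

**Step 10**
Reactants: 17 (2Z,4R,5R)-2-iodo-4-(methoxymethoxy)-6-methyl-1-oxohepta-2,6-dien-5-yl (2R,3R)-2,3-dimethyloxirane-2-carboxylate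
Product: 18 (2Z,4R,5R)-1-hydroxy-2-iodo-4-(methoxymethoxy)-6-methylhepta-2,6-dien-5-yl (2R,3R)-2,3-dimethyloxirane-2-carboxylate
Conditions: NaBH4, CeCl3·7H2O, MeOH, −20 °C
Reagents that add atoms: none
Why: Luche reduction is a clean 1,2-reduction of the enal and leaves the esters, the epoxide and the vinyl iodide alone.

**Step 11**
Reactants: 18 (2Z,4R,5R)-1-hydroxy-2-iodo-4-(methoxymethoxy)-6-methylhepta-2,6-dien-5-yl (2R,3R)-2,3-dimethyloxirane-2-carboxylate
Product: 19 (2Z,4R,5R)-1-bromo-2-iodo-4-(methoxymethoxy)-6-methylhepta-2,6-dien-5-yl (2R,3R)-2,3-dimethyloxirane-2-carboxylate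
Conditions: CBr4, PPh3, CH2Cl2, 0 °C
Reagents that add atoms: tetrabromomethane BrC(Br)(Br)Br
Why: Appel reaction converts the primary allylic alcohol to the bromide without allylic transposition.

**Step 12**
Reactants: 19 (2Z,4R,5R)-1-bromo-2-iodo-4-(methoxymethoxy)-6-methylhepta-2,6-dien-5-yl (2R,3R)-2,3-dimethyloxirane-2-carboxylate; 4 (Z)-4-bromo-3-methylbut-3-enal
Product: 20 (1Z,4R,5S,6R,7R)-1-bromo-4-hydroxy-5-(1-iodoethenyl)-6-(methoxymethoxy)-2,8-dimethylnona-1,8-dien-7-yl (2R,3R)-2,3-dimethyloxirane-2-carboxylate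
Conditions: 4 (1.5 equiv), CrCl2 (4 equiv, nickel-free), THF, 0 °C to rt
Reagents that add atoms: none
Why: Nozaki–Hiyama allylation: the allyl–CrCl2 reagent adds through its γ-carbon (C7) in a chair transition state (anti simple selectivity, which fixes C7 relative to C8), while A(1,3) strain from the iodine holds H6 in the alkene plane so that the aldehyde is expected to approach anti to the C6–O bond (Felkin-type 1,2-induction), and the two vinyl halides are inert to divalent chromium without nickel.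

**Step 13**
Reactants: 20 (1Z,4R,5S,6R,7R)-1-bromo-4-hydroxy-5-(1-iodoethenyl)-6-(methoxymethoxy)-2,8-dimethylnona-1,8-dien-7-yl (2R,3R)-2,3-dimethyloxirane-2-carboxylate
Product: 23 6-O-methoxymethyl vicolide D, via bis-borane 21 (not isolated), via lactone borane 22 (not isolated)
Conditions: 9-BBN (3 equiv), THF, 0 °C to rt; then H2O, Et3N, Pd(PPh3)4 (10 mol %), CO (1 atm), rt; then K3PO4 (aq), THF (2 mM), 65 °C
Reagents that add atoms: carbon monoxide [C-]#[O+]
Why: Proposed new method: 9-BBN hydroborates the isopropenyl group anti to the C5 acyloxy group (setting C4 as in hydroborations of 1,1-disubstituted allylic alcohol derivatives) and leaves the halogenated alkenes alone; at room temperature only the 2-iodoalkene adds to zerovalent palladium, inserts CO and acylates the C8 hydroxyl (the known cyclocarbonylation of 3-iodobut-3-en-1-ols to α-methylene-γ-butyrolactones) while the vinyl bromide and the unactivated borane wait; after phosphate activation and heating the (Z)-vinyl bromide adds, inserts CO and the acyl–Pd species is captured intramolecularly by the B-alkyl borate (carbonylative B-alkyl Suzuki–Miyaura coupling, known intermolecularly), which closes the ten-membered (Z)-enone, so both rings and both ring carbonyl carbons are formed in one operation.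

**Step 14**
Reactants: 23 6-O-methoxymethyl vicolide D
Product: 25 vicolide D, via bipyridinium salt 24 (not isolated)
Conditions: TMSOTf, 2,2′-bipyridyl, CH2Cl2, 0 °C; then H2O
Reagents that add atoms: none
Why: Silyl triflate–bipyridyl acetal exchange turns the MOM ether into a bipyridinium methyl ether that water hydrolyses, a buffered non-protic MOM cleavage chosen to spare the epoxy ester, the enone and the α-methylene lactone.

**Compound list**
1 | 3-butyn-1-ol | C#CCCO | starting material
2 | cyclic (Z)-alkenylalane, 2,4-dimethyl-5,6-dihydro-2H-1,2-oxaluminine | CC1=C[Al](C)OCC1 | intermediate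
3 | (Z)-4-bromo-3-methylbut-3-en-1-ol | OCC/C(C)=C\Br | intermediate
4 | (Z)-4-bromo-3-methylbut-3-enal | O=CC/C(C)=C\Br | intermediate
5 | methyl angelate, methyl (Z)-2-methylbut-2-enoate | C/C=C(/C)C(=O)OC | starting material
6 | angelyl alcohol, (Z)-2-methylbut-2-en-1-ol | C/C=C(/C)CO | intermediate
7 | [(2S,3R)-2,3-dimethyloxiran-2-yl]methanol | OC[C@]1(C)O[C@@H]1C | intermediate
8 | (2R,3R)-2,3-dimethyloxirane-2-carboxylic acid | OC(=O)[C@]1(C)O[C@@H]1C | intermediate
9 | allyl methoxymethyl ether | C=CCOCOC | starting material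
10 | methacrolein | CC(=C)C=O | starting material
11 | (Z)-3-(methoxymethoxy)allyl-diisopinocampheylborane (Ipc groups from (+)-α-pinene) | COCO/C=C\CB([C@@H]1C[C@@H]2C[C@H]([C@H]1C)C2(C)C)[C@@H]1C[C@@H]2C[C@H]([C@H]1C)C2(C)C | intermediate
12 | (3R,4R)-4-(methoxymethoxy)-2-methylhexa-1,5-dien-3-ol | C=C(C)[C@@H](O)[C@H](OCOC)C=C | intermediate
13 | (2R,3R)-2,3-dimethyloxirane-2-carboxylic 2,4,6-trichlorobenzoic anhydride | O=C(OC(=O)[C@]1(C)O[C@@H]1C)c1c(Cl)cc(Cl)cc1Cl | intermediate
14 | (3R,4R)-4-(methoxymethoxy)-2-methylhexa-1,5-dien-3-yl (2R,3R)-2,3-dimethyloxirane-2-carboxylate | C=C(C)[C@@H](OC(=O)[C@]1(C)O[C@@H]1C)[C@H](OCOC)C=C | intermediate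
15 | crotonaldehyde, (E)-but-2-enal | C/C=C/C=O | starting material
16 | (2E,4R,5R)-4-(methoxymethoxy)-6-methyl-1-oxohepta-2,6-dien-5-yl (2R,3R)-2,3-dimethyloxirane-2-carboxylate | C=C(C)[C@@H](OC(=O)[C@]1(C)O[C@@H]1C)[C@H](OCOC)/C=C/C=O | intermediate
17 | (2Z,4R,5R)-2-iodo-4-(methoxymethoxy)-6-methyl-1-oxohepta-2,6-dien-5-yl (2R,3R)-2,3-dimethyloxirane-2-carboxylate | C=C(C)[C@@H](OC(=O)[C@]1(C)O[C@@H]1C)[C@H](OCOC)/C=C(\I)C=O | intermediate
18 | (2Z,4R,5R)-1-hydroxy-2-iodo-4-(methoxymethoxy)-6-methylhepta-2,6-dien-5-yl (2R,3R)-2,3-dimethyloxirane-2-carboxylate | C=C(C)[C@@H](OC(=O)[C@]1(C)O[C@@H]1C)[C@H](OCOC)/C=C(\I)CO | intermediate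
19 | (2Z,4R,5R)-1-bromo-2-iodo-4-(methoxymethoxy)-6-methylhepta-2,6-dien-5-yl (2R,3R)-2,3-dimethyloxirane-2-carboxylate | C=C(C)[C@@H](OC(=O)[C@]1(C)O[C@@H]1C)[C@H](OCOC)/C=C(\I)CBr | intermediate
20 | (1Z,4R,5S,6R,7R)-1-bromo-4-hydroxy-5-(1-iodoethenyl)-6-(methoxymethoxy)-2,8-dimethylnona-1,8-dien-7-yl (2R,3R)-2,3-dimethyloxirane-2-carboxylate | C=C(C)[C@@H](OC(=O)[C@]1(C)O[C@@H]1C)[C@H](OCOC)[C@@H](C(I)=C)[C@H](O)C/C(C)=C\Br | intermediate
21 | bis-borane: 20 with the isopropenyl group converted to (R)-CH(CH3)CH2-B(9-BBN) and the C8 hydroxyl as its 9-BBN borinate | C(B1C2CCCC1CCC2)[C@@H](C)[C@@H](OC(=O)[C@]3(C)O[C@@H]3C)[C@H](OCOC)[C@@H](C(I)=C)[C@H](OB4C5CCCC4CCC5)C/C(C)=C\Br | intermediate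
22 | lactone borane: trans-α-methylene-γ-butyrolactone (C7, C8, C11–C13 closed) carrying the (Z)-3-bromo-2-methylallyl group on C8 and the C3 B-alkyl-9-BBN chain on C7 | C(B1C2CCCC1CCC2)[C@@H](C)[C@@H](OC(=O)[C@]3(C)O[C@@H]3C)[C@H](OCOC)[C@H]4C(=C)C(=O)O[C@@H]4C/C(C)=C\Br | intermediate
23 | 6-O-methoxymethyl vicolide D | C=C1C(=O)O[C@@H]2C/C(C)=C\C(=O)C[C@@H](C)[C@@H](OC(=O)[C@]3(C)O[C@@H]3C)[C@H](OCOC)[C@@H]12 | intermediate
24 | 6-O-[(2,2′-bipyridin-1-ium-1-yl)methyl] vicolide D triflate | C=C1C(=O)O[C@@H]2C/C(C)=C\C(=O)C[C@@H](C)[C@@H](OC(=O)[C@]3(C)O[C@@H]3C)[C@H](OC[n+]4ccccc4-c4ccccn4)[C@@H]12.[O-]S(=O)(=O)C(F)(F)F | intermediate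
25 | vicolide D | C=C1C(=O)O[C@@H]2C/C(C)=C\C(=O)C[C@@H](C)[C@@H](OC(=O)[C@]3(C)O[C@@H]3C)[C@H](O)[C@@H]12 | target

**Step count**
Total: 14 steps. Longest linear sequence: 11 steps (5 → 25 through steps 3, 4, 5, 7, 8, 9, 10, 11, 12, 13, 14).

**Three steps most likely to fail**

Step 13 (double carbonylative cyclisation). The ten-membered ring closure by a carbonylative B-alkyl coupling has no direct precedent. It competes with direct coupling, oligomerisation and base damage to the new α-methylene lactone, and 9-BBN must ignore the 2-iodoalkene. The fallback sets out from 20 and comes back at 23, separating the two ring closures and bringing the ketone carbon in as an aldehyde. Compound 20 is hydroborated with 9-BBN and the B-alkyl-9-BBN is carbonylated under CO in the presence of LiAlH(OtBu)3, then oxidised with buffered H2O2 to the one-carbon-homologated aldehyde F1. Pd(PPh3)4, CO and Et3N at room temperature then close only the lactone, giving the aldehyde lactone F2. An intramolecular Nozaki–Hiyama–Kishi reaction (CrCl2, NiCl2 1 mol %, DMSO/THF, 2 mM) of the (Z)-vinyl bromide with the aldehyde closes the carbocycle as the allylic alcohol F3 (C2 epimers), and Dess–Martin oxidation gives 23.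

Step 12 (Nozaki–Hiyama addition). The induction from C6 is the least certain stereochemical call in the route: if the aldehyde attacks syn to the C6–O bond, the wrong C7/C8 pair forms. The allyl–CrCl2 species could also lose the C6 alkoxy group. The fallback sets out from 19 (with 4) and comes back at 20, replacing substrate control by catalyst control. Zinc insertion into 19 (Zn dust, THF, 0 °C) and trapping with iPrOBpin gives the 2-iodoallyl pinacolboronate F4. Chiral phosphoric acid catalysed allylboration of 4 ((S)-TRIP 5 mol %, toluene, −30 °C) then goes through a closed chair transition state in which the catalyst fixes the aldehyde face and the anti relationship fixes C7, giving 20.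

Step 9 (α-iodination). The γ-alkoxy stereocenter can epimerise through the dienolate, and aqueous iodine may attack the isopropenyl group. The fallback sets out from 16 and comes back at 20, bringing the iodine in after the C7–C8 bond from a ketone. Luche reduction of 16 gives the (E)-allylic alcohol F5 and Appel bromination gives the allylic bromide F6. CrCl2-mediated addition to 4 gives the vinyl-substituted homoallylic alcohol F7 (facial control is weaker here without the iodine). Tsuji–Wacker oxidation (PdCl2, CuCl, O2, DMF/H2O) of the monosubstituted vinyl group gives the methyl ketone F8. This is condensed with hydrazine to the hydrazone F9, which Barton's vinyl iodide synthesis (I2, tetramethylguanidine, THF, 0 °C) converts to 20.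

**Further compounds**
F1 | step 13 | aldehyde: 20 with the isopropenyl group replaced by (R)-CH(CH3)CH2CHO | O=CC[C@@H](C)[C@@H](OC(=O)[C@]1(C)O[C@@H]1C)[C@H](OCOC)[C@@H](C(I)=C)[C@H](O)C/C(C)=C\Br
F2 | step 13 | aldehyde lactone: F1 with the 8,12-α-methylene-γ-butyrolactone closed | O=CC[C@@H](C)[C@@H](OC(=O)[C@]1(C)O[C@@H]1C)[C@H](OCOC)[C@H]2C(=C)C(=O)O[C@@H]2C/C(C)=C\Br
F3 | step 13 | 2-hydroxy analogue of 23 (allylic alcohol, both C2 epimers) | C=C1C(=O)O[C@@H]2C/C(C)=C\C(O)C[C@@H](C)[C@@H](OC(=O)[C@]3(C)O[C@@H]3C)[C@H](OCOC)[C@@H]12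
F4 | step 12 | pinacolboronate corresponding to bromide 19 | C=C(C)[C@@H](OC(=O)[C@]1(C)O[C@@H]1C)[C@H](OCOC)/C=C(\I)CB1OC(C)(C)C(C)(C)O1
F5 | step 9 | (2E,4R,5R)-1-hydroxy-4-(methoxymethoxy)-6-methylhepta-2,6-dien-5-yl (2R,3R)-2,3-dimethyloxirane-2-carboxylate | C=C(C)[C@@H](OC(=O)[C@]1(C)O[C@@H]1C)[C@H](OCOC)/C=C/CO
F6 | step 9 | (2E,4R,5R)-1-bromo-4-(methoxymethoxy)-6-methylhepta-2,6-dien-5-yl (2R,3R)-2,3-dimethyloxirane-2-carboxylate | C=C(C)[C@@H](OC(=O)[C@]1(C)O[C@@H]1C)[C@H](OCOC)/C=C/CBr
F7 | step 9 | des-iodo analogue of 20 (ethenyl in place of 1-iodoethenyl) | C=C(C)[C@@H](OC(=O)[C@]1(C)O[C@@H]1C)[C@H](OCOC)[C@@H](C=C)[C@H](O)C/C(C)=C\Br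
F8 | step 9 | methyl ketone analogue of 20 (acetyl in place of 1-iodoethenyl) | C=C(C)[C@@H](OC(=O)[C@]1(C)O[C@@H]1C)[C@H](OCOC)[C@@H](C(C)=O)[C@H](O)C/C(C)=C\Br
F9 | step 9 | hydrazone of F8 | C=C(C)[C@@H](OC(=O)[C@]1(C)O[C@@H]1C)[C@H](OCOC)[C@@H](C(C)=NN)[C@H](O)C/C(C)=C\Br
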